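Early times give you rates, but you are asked about Tuesday's flask at 52 min, and by then Monday's run gains just 0.0190 M in its last 19.0 min. So read the ends of the runs.

| flask | Sub | Rgt | Prd | time |
|---|---|---|---|---|
| Friday's | 1.00 M | 1.00 M |  |  |
| Monday's | 2.00 M | 1.00 M |  |  |
| Saturday's | 1.00 M | 1.00 M | 0.300 M |  |
| Tuesday's | 2.00 M | 0.330 M |  | 52 min |

- Friday's run (time / min: [Prd] / M): 2.1: 0.037; 3.3: 0.070; 5.2: 0.136; 8.3: 0.226; 13: 0.323; 21: 0.407; 33: 0.462; 52: 0.488
- Monday's run (time / min: [Prd] / M): 2.1: 0.064; 3.3: 0.137; 5.2: 0.258; 8.3: 0.409; 13: 0.546; 21: 0.655; 33: 0.708; 52: 0.727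
- Saturday's run (time / min: [Prd] / M): 2.1: 0.357; 3.3: 0.409; 5.2: 0.470; 8.3: 0.558; 13: 0.647; 21: 0.728; 33: 0.780; 52: 0.801

(scatter of a reading: 0.003 M)

* the exponent of [Sub] in the starting rate at the charge of the Friday's run (at the point where two percent of the Sub have become Prd) (one fixed amount of Prd, the same in the runs compared)
* Prd in the Tuesday's run at 52 min, as a share of the Sub charged

- Overall: Sub + Rgt -> Prd.
- Constant volume, constant temperature.
- An order is taken over about fifteen percent of the charge, up and down.

Tuesday's flask charges c_Rgt 0.330 M against c_Sub 2.00 M, so Rgt is the limiting reagent. Write its balance: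

charge of Rgt = c_Prd made + the rest

Two amounts, then. Monday's run has the same Sub charge and reads 0.727 M made at 52 min, against a rest of 0.273 M of its Rgt charge:

c_Prd made / charge of Rgt = 0.727

This capture share, the fraction of charged Rgt standing as Prd made at 52 min, reads 0.488 in Friday's run and 0.501 in Saturday's run, which adds 0.300 M Prd to the same charge. It is higher at Monday's Sub charge than at Friday's.

My own reckoning assumes that Rgt leaves by pseudo-first-order routes at a given Sub charge, so the share ignores the Rgt charge:

c_Prd on Tuesday ≈ 0.240 M, or 12.0% of Sub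

The forecast gives an order of 0.7 in Sub and, for Tuesday's flask, 13.2%, more than my figure; of the plateaus it says “Something is lost in competition”.

The flask gives 12.6% and an order of 0.64, and both forecast values hold within their margins.

    Sub → Int (0.3024 min⁻¹)
    Int + Rgt → Prd (0.06840 L mol⁻¹ min⁻¹)
    Int → Sid (0.02712 min⁻¹)
    Sub + Rgt + Prd → 2 Prd (0.05622 L² mol⁻² min⁻¹)
    Rgt → X (0.02166 min⁻¹)

The step from Sub + Rgt + Prd to two Prd makes no difference to Tuesday's yield. Tuesday's capture share comes to 0.764, above Monday's 0.727, which leaves 0.0770 M of Tuesday's Rgt charge outside Prd at 52 min.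

Readings and results stem from a simulated flask for an exercise; noise was put on by code.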